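The benzene ring (ring A, the only ring) of the target carries the carboxyl carbon on C-1 and the benzylic carbon C-1′ on the neighbouring C-6, with oxygen on C-2 beside the carboxyl; the key step exploits this contiguous C-2/C-1/C-6 pattern. Both ring–carbon bonds are cut together, leading back to 3,5-dimethoxybenzyne and dimethyl malonate. In step 4 fluoride unmasks the aryne from an ortho-silylaryl triflate carrying two methoxy groups, and formal insertion into a malonate C–C(=O) bond installs the C-1 ester and the C-6 acetate arm in one operation. The homophthalate is then carried through an isocoumarin, which masks the keto acid during peri O-demethylation and is opened by hydroxide last.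

Key step: step 4

Remark: the target has no stereocentre; it is assumed to be isolable as the open keto acid, which cold, weakly acidic work-up should not dehydrate back to the isocoumarin.

Step 1
Reactants: 1 3,5-dimethoxyphenol
Product: 2 3,5-dimethoxyphenyl N-isopropylcarbamate
Conditions: i-PrNCO, Et3N (cat.), CH2Cl2, rt
Reagents that add atoms: isopropyl isocyanate, CC(C)N=C=O
Why: Base-catalysed addition of the phenol O–H across the isocyanate (carbamoylation) should give a secondary aryl carbamate that directs the metalation and is later removed under mild base.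

Step 2
Reactants: 2 3,5-dimethoxyphenyl N-isopropylcarbamate
Product: 6 3,5-dimethoxy-2-(trimethylsilyl)phenyl N-isopropylcarbamate, via N-silyl carbamate 3 (not isolated), via aryllithium 4 (not isolated), via bis-silyl carbamate 5 (not isolated)
Conditions: TBSOTf, TMEDA, Et2O, 0 °C to rt; n-BuLi, TMEDA, −78 °C; TMSCl, −78 °C to rt; then cold aq. NaHSO4, brief
Reagents that add atoms: chlorotrimethylsilane, C[Si](C)(C)Cl; tert-butyldimethylsilyl triflate, CC(C)(C)[Si](C)(C)OS(=O)(=O)C(F)(F)F (N-silyl group of 3, 4 and 5 only, lost on work-up); n-butyllithium, [Li]CCCC (lithium of 4 only)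
Why: Transient N-silylation makes the carbamate tertiary, so directed ortho-metalation should occur at C-2, flanked by the carbamate and a methoxy group (C-2 and C-6 are equivalent), and TMSCl traps the aryllithium before the labile N–Si bond is hydrolysed on work-up.

Step 3
Reactants: 6 3,5-dimethoxy-2-(trimethylsilyl)phenyl N-isopropylcarbamate
Product: 8 3,5-dimethoxy-2-(trimethylsilyl)phenyl trifluoromethanesulfonate, via silylphenol 7 (not isolated)
Conditions: DBU, Et2NH, MeCN, 40 °C; then PhNTf2, rt
Reagents that add atoms: N-phenylbis(trifluoromethanesulfonimide), O=S(=O)(N(c1ccccc1)S(=O)(=O)C(F)(F)F)C(F)(F)F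
Why: DBU-promoted E1cB loss of isopropyl isocyanate (scavenged by Et2NH as a urea) should free the phenoxide, which is sulfonylated in the same pot, so that the sensitive ortho-silylphenol is never handled.

Step 4
Reactants: 8 3,5-dimethoxy-2-(trimethylsilyl)phenyl trifluoromethanesulfonate; 9 dimethyl malonate
Product: 13 dimethyl 3,5-dimethoxyhomophthalate (methyl 2,4-dimethoxy-6-(2-methoxy-2-oxoethyl)benzoate), via aryne 10 (not isolated), via aryl anion 11 (not isolated), via benzocyclobutenoxide 12 (not isolated)
Conditions: 9 (2–3 equiv), KF, 18-crown-6, THF, 0 °C to rt, slow addition of 8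
Reagents that add atoms: none
Why: Fluoride attacks silicon and triflate departs, releasing aryne 10; the malonate anion of 9 adds to the aryne carbon remote from the flanking methoxy group (the future C-6), so that aryl anion 11 carries its charge on the carbon beside that oxygen (the future C-1). The anion then attacks the adjacent ester carbonyl in a 4-exo-trig closure to benzocyclobutenoxide 12, the only ring formed, and the strained alkoxide fragments at once to the aryl ester and a stabilised ester enolate, so that no new ring remains in 13. The closest known reaction type is the fluoride-induced insertion of arynes into the C–C(=O) sigma bond of malonates and beta-keto esters (aryne acyl-alkylation). Compound 13 has no stereocentre, and the two centres of 12 are transient and without consequence. The step needs regioselective addition to an unsymmetrical aryne, and this is secured by the sigma-withdrawing methoxy substituent adjacent to the strained bond, which distorts the aryne so that the nucleophile enters at the far carbon. An excess of 9 and slow release of the aryne should hold back plain alpha-arylation and a second arylation of 13.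

Step 5
Reactants: 13 dimethyl 3,5-dimethoxyhomophthalate
Product: 14 3,5-dimethoxyhomophthalic acid (2-(carboxymethyl)-4,6-dimethoxybenzoic acid)
Conditions: KOH, EtOH/H2O, reflux; then aq. HCl, 0 °C
Reagents that add atoms: potassium hydroxide, [K+].[OH-]
Why: Saponification by acyl–oxygen cleavage should remove both methyl esters, the doubly ortho-substituted aryl ester needing prolonged heating, and cold acidification frees the diacid without protodecarboxylation.

Step 6
Reactants: 14 3,5-dimethoxyhomophthalic acid
Product: 15 6,8-dimethoxyisochromane-1,3-dione (3,5-dimethoxyhomophthalic anhydride)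
Conditions: Ac2O, toluene, reflux
Reagents that add atoms: none
Why: Cyclodehydration of the 1,5-diacid by acyl exchange with acetic anhydride should give the six-membered cyclic anhydride; base is left out so that C-4 is not acetylated.

Step 7
Reactants: 16 12-hydroxydodecanoic acid
Product: 17 12-acetoxydodecanoic acid
Conditions: Ac2O, pyridine, DMAP (cat.), CH2Cl2, rt; aq. quench
Reagents that add atoms: acetic anhydride, CC(=O)OC(C)=O
Why: Nucleophile-catalysed O-acetylation of the primary alcohol should leave the carboxylic acid unchanged after the aqueous quench, and the acetate is removed in the last step at no extra cost.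

Step 8
Reactants: 17 12-acetoxydodecanoic acid
Product: 18 12-acetoxydodecanoyl chloride
Conditions: (COCl)2, DMF (cat.), CH2Cl2, 0 °C to rt; used crude
Reagents that add atoms: oxalyl chloride, O=C(Cl)C(=O)Cl
Why: Chlorination of the acid through the chloroiminium species formed from DMF and oxalyl chloride is neutral and cold, so the acetate should survive and all by-products are gases.

Step 9
Reactants: 15 6,8-dimethoxyisochromane-1,3-dione; 18 12-acetoxydodecanoyl chloride
Product: 21 11-(6,8-dimethoxy-1-oxo-1H-isochromen-3-yl)undecyl acetate, via C-acyl anhydride 19 (not isolated), via keto acid 20 (not isolated)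
Conditions: TMG (1,1,3,3-tetramethylguanidine), Et3N, MeCN, −10 °C to rt; aq. HCl work-up; crude, wet AcOH, 90 °C; then Ac2O, 120 °C
Reagents that add atoms: none
Why: TMG forms the soluble enolate of the anhydride, which should be C-acylated at C-4 by the acid chloride while Et3N takes up HCl; warm aqueous acetic acid then opens the acylated anhydride with loss of CO2 to keto acid 20, and acetic anhydride closes it to the enol lactone while re-acetylating any terminal hydroxyl freed on the way (the standard homophthalic anhydride route to 3-substituted isocoumarins).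

Step 10
Reactants: 21 11-(6,8-dimethoxy-1-oxo-1H-isochromen-3-yl)undecyl acetate
Product: 23 11-(8-hydroxy-6-methoxy-1-oxo-1H-isochromen-3-yl)undecyl acetate, via aryloxydichloroborane 22 (not isolated)
Conditions: BCl3, CH2Cl2, −78 to 0 °C; then H2O, 0 °C
Reagents that add atoms: boron trichloride, ClB(Cl)Cl (boron and chlorine of 22 only; nothing from it remains in 23)
Why: BCl3 should bind the lactone carbonyl and the peri C-8 methoxy oxygen in a six-membered chelate, so that chloride dealkylates only that ether (chelation-controlled demethylation) and the C-6 methoxy group, the enol lactone and the acetate are left alone at low temperature.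

Step 11
Reactants: 23 11-(8-hydroxy-6-methoxy-1-oxo-1H-isochromen-3-yl)undecyl acetate
Product: 24 2-hydroxy-6-(13-hydroxy-2-oxotridecyl)-4-methoxybenzoic acid (CNP0165592.0)
Conditions: LiOH·H2O, THF/H2O, rt; then 1 M HCl to pH 3, 0 °C
Reagents that add atoms: lithium hydroxide, [Li+].[OH-]
Why: Hydroxide should open the enol lactone at the acyl carbon, the released enolate tautomerising to the benzyl ketone, and saponify the acetate in the same pot; alcohol co-solvents are avoided so that no hindered salicylate ester forms, and cold acidification gives the free keto acid.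

Compound list
1 | 3,5-dimethoxyphenol | COc1cc(O)cc(OC)c1 | starting material
2 | 3,5-dimethoxyphenyl N-isopropylcarbamate | COc1cc(OC)cc(OC(=O)NC(C)C)c1 | intermediate
3 | 3,5-dimethoxyphenyl N-(tert-butyldimethylsilyl)-N-isopropylcarbamate (formed in the flask, step 2) | COc1cc(OC)cc(OC(=O)N(C(C)C)[Si](C)(C)C(C)(C)C)c1 | intermediate
4 | 2-lithio-3,5-dimethoxyphenyl N-(tert-butyldimethylsilyl)-N-isopropylcarbamate (formed in the flask, step 2) | COc1cc(OC)c([Li])c(OC(=O)N(C(C)C)[Si](C)(C)C(C)(C)C)c1 | intermediate
5 | 3,5-dimethoxy-2-(trimethylsilyl)phenyl N-(tert-butyldimethylsilyl)-N-isopropylcarbamate (formed in the flask, step 2) | COc1cc(OC)c([Si](C)(C)C)c(OC(=O)N(C(C)C)[Si](C)(C)C(C)(C)C)c1 | intermediate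
6 | 3,5-dimethoxy-2-(trimethylsilyl)phenyl N-isopropylcarbamate | COc1cc(OC)c([Si](C)(C)C)c(OC(=O)NC(C)C)c1 | intermediate
7 | 3,5-dimethoxy-2-(trimethylsilyl)phenol (formed in the flask as its DBU-H phenoxide, step 3) | COc1cc(O)c([Si](C)(C)C)c(OC)c1 | intermediate
8 | 3,5-dimethoxy-2-(trimethylsilyl)phenyl trifluoromethanesulfonate (key-step precursor) | COc1cc(OC)c([Si](C)(C)C)c(OS(=O)(=O)C(F)(F)F)c1 | intermediate
9 | dimethyl malonate | COC(=O)CC(=O)OC | starting material
10 | 3,5-dimethoxybenzyne (1,2-didehydro-3,5-dimethoxybenzene; formed in the flask, step 4) | COC1=CC(OC)=CC#C1 | intermediate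
11 | aryl anion of dimethyl 2-(3,5-dimethoxyphenyl)malonate, charge on ring C-2 beside the methoxy group (potassium counter-ion; formed in the flask, step 4) | COC(=O)C(C(=O)OC)c1cc(OC)cc(OC)[c-]1 | intermediate
12 | methyl 2,3,5-trimethoxy-2-oxido-1,2-dihydrobenzocyclobutene-1-carboxylate (potassium alkoxide; transient, racemic, both relative configurations; formed in the flask, step 4) | COC(=O)C1c2cc(OC)cc(OC)c2C1([O-])OC | intermediate
13 | dimethyl 3,5-dimethoxyhomophthalate (methyl 2,4-dimethoxy-6-(2-methoxy-2-oxoethyl)benzoate; key-step product) | COC(=O)Cc1cc(OC)cc(OC)c1C(=O)OC | intermediate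
14 | 3,5-dimethoxyhomophthalic acid (2-(carboxymethyl)-4,6-dimethoxybenzoic acid) | OC(=O)Cc1cc(OC)cc(OC)c1C(=O)O | intermediate
15 | 6,8-dimethoxyisochromane-1,3-dione | COc1cc2CC(=O)OC(=O)c2c(OC)c1 | intermediate
16 | 12-hydroxydodecanoic acid | OCCCCCCCCCCCC(=O)O | starting material
17 | 12-acetoxydodecanoic acid | CC(=O)OCCCCCCCCCCCC(=O)O | intermediate
18 | 12-acetoxydodecanoyl chloride | CC(=O)OCCCCCCCCCCCC(=O)Cl | intermediate
19 | 12-(6,8-dimethoxy-1,3-dioxoisochroman-4-yl)-12-oxododecyl acetate (drawn as the keto tautomer; formed in the flask as its enolate, step 9) | CC(=O)OCCCCCCCCCCCC(=O)C1C(=O)OC(=O)c2c(OC)cc(OC)cc21 | intermediate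
20 | 2-(13-acetoxy-2-oxotridecyl)-4,6-dimethoxybenzoic acid (formed in the flask, step 9) | CC(=O)OCCCCCCCCCCCC(=O)Cc1cc(OC)cc(OC)c1C(=O)O | intermediate
21 | 11-(6,8-dimethoxy-1-oxo-1H-isochromen-3-yl)undecyl acetate | CC(=O)OCCCCCCCCCCCc1cc2cc(OC)cc(OC)c2c(=O)o1 | intermediate
22 | 11-[8-(dichloroboranyloxy)-6-methoxy-1-oxo-1H-isochromen-3-yl]undecyl acetate (boron chelated to the lactone carbonyl; formed in the flask, step 10) | CC(=O)OCCCCCCCCCCCc1cc2cc(OC)cc(OB(Cl)Cl)c2c(=O)o1 | intermediate
23 | 11-(8-hydroxy-6-methoxy-1-oxo-1H-isochromen-3-yl)undecyl acetate | CC(=O)OCCCCCCCCCCCc1cc2cc(OC)cc(O)c2c(=O)o1 | intermediate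
24 | 2-hydroxy-6-(13-hydroxy-2-oxotridecyl)-4-methoxybenzoic acid (CNP0165592.0) | COc1cc(O)c(C(=O)O)c(CC(=O)CCCCCCCCCCCO)c1 | target

Total step count: 11. Longest linear sequence: 9 steps (steps 1 to 6 and 9 to 11); steps 7 and 8 are a two-step side branch that joins at step 9.

The three steps most likely to fail

Step 4 (key step). The aryl anion may be protonated before it closes the four-membered ring, so that plain alpha-arylation of the malonate competes with insertion; the product may also be arylated a second time, or addition to the aryne may lose its orientation. The fallback avoids the aryne and sets out from 9. Palladium-catalysed alpha-arylation with commercial 1-bromo-3,5-dimethoxybenzene (Pd(dba)2, dba = dibenzylideneacetone, P(t-Bu)3, K3PO4, toluene, 70 °C) should give dimethyl 2-(3,5-dimethoxyphenyl)malonate F1, which is also what the alpha-arylation side path of step 4 would deliver. Krapcho demethoxycarbonylation (LiCl, wet DMSO, 150 °C) should give methyl 2-(3,5-dimethoxyphenyl)acetate F2. Vilsmeier–Haack formylation (POCl3, DMF) at the ring carbon ortho to the acetate arm and para to a methoxy group should give methyl 2-(2-formyl-3,5-dimethoxyphenyl)acetate F3. Pinnick oxidation (NaClO2, NaH2PO4, 2-methyl-2-butene, t-BuOH/H2O) should give 2,4-dimethoxy-6-(2-methoxy-2-oxoethyl)benzoic acid F4, and saponification (KOH, aq. EtOH) comes back to the route at 14.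

Step 9. The ambident anhydride enolate may be acylated on oxygen, the anhydride or the acid chloride may be hydrolysed before they meet, or the telescoped ring opening, loss of CO2 and lactonisation may stop part-way. The fallback sets out from 14, bypassing 15. Heating the diacid with an excess of 18 without solvent or base at about 200 °C should bring about anhydride formation, C-acylation, acyl-lactone rearrangement and thermal loss of CO2 in one operation. It comes back to the route at 21 and makes no new compound (F0).

Step 2. Deprotonation may occur at C-4 between the two methoxy groups instead of beside the carbamate, the carbamoyl group may migrate to carbon (anionic ortho-Fries shift) if the aryllithium warms, or the very electron-rich arylsilane may suffer ipso-protodesilylation in the acidic wash. The fallback sets out from 1. Bromination (NBS, CH2Cl2, −78 °C, with removal of any 4-bromo isomer) should give 2-bromo-3,5-dimethoxyphenol F5, and O-silylation (HMDS, THF, 65 °C) should give (2-bromo-3,5-dimethoxyphenoxy)trimethylsilane F6. Bromine–lithium exchange (n-BuLi, THF, −78 °C) should then trigger a retro-Brook oxygen-to-carbon silyl shift to the lithium salt of 7, which Tf2O converts into 8, where the route is rejoined.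

Further compounds
F1 | step 4 | dimethyl 2-(3,5-dimethoxyphenyl)malonate | COC(=O)C(C(=O)OC)c1cc(OC)cc(OC)c1
F2 | step 4 | methyl 2-(3,5-dimethoxyphenyl)acetate | COC(=O)Cc1cc(OC)cc(OC)c1
F3 | step 4 | methyl 2-(2-formyl-3,5-dimethoxyphenyl)acetate | COC(=O)Cc1cc(OC)cc(OC)c1C=O
F4 | step 4 | 2,4-dimethoxy-6-(2-methoxy-2-oxoethyl)benzoic acid | COC(=O)Cc1cc(OC)cc(OC)c1C(=O)O
F0 | step 9 | none | none
F5 | step 2 | 2-bromo-3,5-dimethoxyphenol | COc1cc(O)c(Br)c(OC)c1
F6 | step 2 | (2-bromo-3,5-dimethoxyphenoxy)trimethylsilane | COc1cc(O[Si](C)(C)C)c(Br)c(OC)c1
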